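Ring A is cut across C3–C4 and C5–C10 (labdane numbering throughout) into a 2-silyloxy-4-methoxypenta-1,3-diene and methyl (E)-2-methyl-4-oxobut-2-enoate. A single catalytic enantioselective Diels–Alder reaction closes ring A, copies the dienophile geometry into the vicinal pair C4 (quaternary: methyl β, ester α) and C5 (H α, formyl β), and leaves C2 as a ketone with the methyl-bearing C10 as its enone β-carbon. The step thus exploits the C4/C5 stereodiad lying next to the C2–C1–C10 3-methylcyclohexenone pattern of ring A. Conjugate methallylation at C10, ozonolysis and aldol closure then build ring B; the chain is added at C9, followed by methylenation, olefination and saponification.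

Key step: step 3

Assumption: the (S)-configured oxazaborolidinium is written in step 3 on the basis of the usual model for a boron-bound formyl group; should this enal expose the other face, the mirror-image catalyst is used and nothing else changes.

Step 1
Reactants: 1 (E)-4-methoxypent-3-en-2-one
Product: 3 tert-butyl{[(3E)-4-methoxypenta-1,3-dien-2-yl]oxy}dimethylsilane, via potassium dienolate 2 (not isolated)
Conditions: KN(SiMe3)2, THF, −78 °C; then TBSCl, −78 °C → rt
Reagents that add atoms: tert-butyldimethylsilyl chloride, CC(C)(C)[Si](C)(C)Cl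
Why: Kinetic deprotonation of the vinylogous ester at the acetyl methyl group (α′) and O-silylation of the cross-conjugated enolate (silyl enol ether formation) should give the 2-silyloxy diene with the E enol-ether geometry of 1 unchanged; the tert-butyldimethylsilyl group is used in place of trimethylsilyl so that the diene survives the acidic catalyst of step 3 and does not feed an achiral silyl-cation pathway.

Step 2
Reactants: 4 methyl tiglate (methyl (2E)-2-methylbut-2-enoate)
Product: 5 methyl (2E)-2-methyl-4-oxobut-2-enoate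
Conditions: SeO2, 1,4-dioxane, reflux
Reagents that add atoms: selenium dioxide, O=[Se]=O
Why: Allylic oxidation by SeO2 (ene reaction, [2,3]-sigmatropic shift, then oxidation of the allylic alcohol) attacks the γ-methyl group of the enoate and should deliver the aldehyde with the E geometry (formyl trans to the ester) intact.

Step 3
Reactants: 3 tert-butyl{[(3E)-4-methoxypenta-1,3-dien-2-yl]oxy}dimethylsilane; 5 methyl (2E)-2-methyl-4-oxobut-2-enoate
Product: 7 methyl (1R,2R)-2-formyl-1,3-dimethyl-5-oxocyclohex-3-ene-1-carboxylate, via cycloadduct 6 (not isolated)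
Conditions: (S)-1-(2-methylphenyl)-3,3-diphenyltetrahydro-1H,3H-pyrrolo[1,2-c][1,3,2]oxazaborole (20 mol%), Tf2NH (20 mol%), CH2Cl2, −78 °C; then CF3CO2H, −40 °C → 0 °C
Reagents that add atoms: none
Why: Coordination of the formyl oxygen of 5 to the cationic boron lowers the dienophile LUMO, and diene 3 adds in a concerted but asynchronous [4+2] cycloaddition in which the silyloxy-bearing CH2 terminus (C3) bonds first to the ester-bearing β-carbon (C4) and the methoxy-bearing terminus (C10) then closes onto C5. The closest known reaction type is the cationic-oxazaborolidine-catalysed Diels–Alder reaction of 1-alkoxy-3-silyloxy dienes with α,β-unsaturated aldehydes. Ring A is closed by intermolecular suprafacial–suprafacial [4π+2π] cycloaddition, both ring bonds (C3–C4 and C5–C10) forming in the same event, after which acid hydrolyses the silyl enol ether to the C2 ketone and eliminates methanol across C1–C10 to give the enone. The relative configuration of C4 and C5 (formyl cis to the C4 methyl, trans to the ester) is copied from the E geometry of 5, and the absolute configuration of both centres is set by the catalyst, which leaves one enantioface of the bound enal open; the methoxy-bearing centre of 6 is irrelevant because it is lost. The step needs regioselectivity, secured because both donor groups of 3 polarise the diene toward its CH2 terminus while the activated formyl group polarises 5 toward C4, and enantioface selectivity, secured by the catalyst and helped by the robust silyl group. Because C5 of 7 is α to the aldehyde and γ to the enone, 7 is kept cold and carried into step 4 at once.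

Step 4
Reactants: 7 methyl (1R,2R)-2-formyl-1,3-dimethyl-5-oxocyclohex-3-ene-1-carboxylate
Product: 8 methyl (1R,2R)-2-ethenyl-1,3-dimethyl-5-oxocyclohex-3-ene-1-carboxylate
Conditions: Zn, CH2I2, Ti(OiPr)4, THF, 0 °C → rt
Reagents that add atoms: diiodomethane, ICI
Why: Carbonyl methylenation by the gem-dizinc reagent CH2(ZnI)2 in the presence of Ti(OiPr)4 is non-basic and selective for aldehydes over ketones, so the formyl group should become a vinyl group (a masked C6 aldehyde that tolerates TiCl4) without enolisation at C5, whose configuration is therefore kept.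

Step 5
Reactants: 8 methyl (1R,2R)-2-ethenyl-1,3-dimethyl-5-oxocyclohex-3-ene-1-carboxylate; 9 methallyltrimethylsilane
Product: 10 methyl (1R,2R,3S)-2-ethenyl-1,3-dimethyl-3-(2-methylprop-2-en-1-yl)-5-oxocyclohexane-1-carboxylate
Conditions: TiCl4, CH2Cl2, −78 °C → −40 °C
Reagents that add atoms: none
Why: Hosomi–Sakurai conjugate allylation: the TiCl4-bound enone is attacked at C10 by the γ-carbon of the allylsilane, and because allylic strain with the C10 methyl holds the C5 vinyl group pseudoaxial, axial attack anti to it should place the new CH2 (C9) on the α face and the C10 methyl on the β face, the arrangement needed for the trans ring fusion.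

Step 6
Reactants: 10 methyl (1R,2R,3S)-2-ethenyl-1,3-dimethyl-3-(2-methylprop-2-en-1-yl)-5-oxocyclohexane-1-carboxylate
Product: 12 methyl (1R,2R,3S)-2-formyl-1,3-dimethyl-5-oxo-3-(2-oxopropyl)cyclohexane-1-carboxylate, via bis-ozonide 11 (not isolated)
Conditions: O3, CH2Cl2, −78 °C; then Me2S, −78 °C → rt
Reagents that add atoms: ozone, [O-][O+]=O
Why: Ozonolysis with reductive work-up cleaves both terminal alkenes in one operation, the vinyl group returning the C6 aldehyde and the methallyl group giving the C8 methyl ketone; no stereocentre is formed and the α-branched aldehyde is kept neutral and used directly.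

Step 7
Reactants: 12 methyl (1R,2R,3S)-2-formyl-1,3-dimethyl-5-oxo-3-(2-oxopropyl)cyclohexane-1-carboxylate
Product: 14 methyl (1R,4aR,8aR)-1,4a-dimethyl-3,6-dioxo-1,2,3,4,4a,5,6,8a-octahydronaphthalene-1-carboxylate, via β-hydroxy ketone 13 (not isolated)
Conditions: KOH, MeOH, 0 °C → rt
Reagents that add atoms: none
Why: Intramolecular aldol condensation (6-enolendo-exo-trig addition of the methyl ketone enolate carbon C7 to the C6 aldehyde, then E1cB dehydration) closes ring B as the conjugated C6=C7–C8 enone; aldol reactions of the C2 ketone can only give bridged ketols that cannot dehydrate and revert, and the C5/C10 relationship set in steps 3 and 5 becomes the trans ring fusion.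

Step 8
Reactants: 14 methyl (1R,4aR,8aR)-1,4a-dimethyl-3,6-dioxo-1,2,3,4,4a,5,6,8a-octahydronaphthalene-1-carboxylate
Product: 15 methyl (1R,3S,4aR,8aR)-3,6-dihydroxy-1,4a-dimethyl-1,2,3,4,4a,5,6,8a-octahydronaphthalene-1-carboxylate (2β-OH; either C8 carbinol epimer)
Conditions: NaBH4, CeCl3·7H2O, MeOH, −40 °C → 0 °C
Reagents that add atoms: none
Why: Luche reduction reduces both ketones 1,2, and at C2 hydride should arrive from the α face because the β face of the rigid trans-fused chair is closed by the syn-axial methyl groups on C4 and C10, which sets the axial 2β-hydroxyl; the allylic C8 carbinol is only a transient centre.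

Step 9
Reactants: 15 methyl (1R,3S,4aR,8aR)-3,6-dihydroxy-1,4a-dimethyl-1,2,3,4,4a,5,6,8a-octahydronaphthalene-1-carboxylate
Product: 16 methyl (1R,3S,4aR,8aR)-3-hydroxy-1,4a-dimethyl-6-oxo-1,2,3,4,4a,5,6,8a-octahydronaphthalene-1-carboxylate
Conditions: MnO2, CH2Cl2, rt
Reagents that add atoms: none
Why: Chemoselective oxidation of the allylic alcohol by activated MnO2 restores the C6=C7–C8 enone, while the saturated 2β-hydroxyl, shielded by two syn-axial methyl groups, should not be oxidised; no stereocentre is affected.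

Step 10
Reactants: 17 2-(2-bromoethyl)-2-methyl-1,3-dioxolane
Product: 18 2-(2-iodoethyl)-2-methyl-1,3-dioxolane
Conditions: NaI, acetone, reflux
Reagents that add atoms: sodium iodide, [Na+].[I-]
Why: Finkelstein halide exchange (SN2), driven by precipitation of NaBr, converts the commercial bromide into the more reactive iodide.

Step 11
Reactants: 16 methyl (1R,3S,4aR,8aR)-3-hydroxy-1,4a-dimethyl-6-oxo-1,2,3,4,4a,5,6,8a-octahydronaphthalene-1-carboxylate; 18 2-(2-iodoethyl)-2-methyl-1,3-dioxolane
Product: 20 methyl (1R,3S,4aS,5S,8aR)-3-hydroxy-1,4a-dimethyl-5-[2-(2-methyl-1,3-dioxolan-2-yl)ethyl]-6-oxo-1,2,3,4,4a,5,6,8a-octahydronaphthalene-1-carboxylate, via dilithium alkoxide enolate 19 (not isolated)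
Conditions: LiN(iPr)2 (2.2 equiv), THF, −78 °C; then 18, DMPU, −78 °C → 0 °C
Reagents that add atoms: none
Why: Kinetic α′-deprotonation of the enone, whose C6=C7 bond blocks enolisation toward C7, gives the C9 enolate beside the lithium alkoxide of the hindered 2β-hydroxyl, and SN2 C-alkylation by the primary iodide (enolate alkylation) is expected anti to the angular C10 methyl, so that the chain is first α (axial); either C9 epimer converges in step 12.

Step 12
Reactants: 20 methyl (1R,3S,4aS,5S,8aR)-3-hydroxy-1,4a-dimethyl-5-[2-(2-methyl-1,3-dioxolan-2-yl)ethyl]-6-oxo-1,2,3,4,4a,5,6,8a-octahydronaphthalene-1-carboxylate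
Product: 22 methyl (1R,3S,4aS,5R,8aR)-3-hydroxy-1,4a-dimethyl-5-[2-(2-methyl-1,3-dioxolan-2-yl)ethyl]-6-oxodecahydronaphthalene-1-carboxylate, via C9-epimeric ketone 21 (not isolated)
Conditions: H2 (1 atm), 10% Pd/C, EtOAc, rt; then NaOMe, MeOH, rt
Reagents that add atoms: none
Why: Heterogeneous catalytic hydrogenation saturates the conjugated C6=C7 bond without creating a stereocentre, and methoxide-mediated epimerisation through the C8 enolate then moves the C9 chain to the equatorial β position (9α-H), the thermodynamically preferred arrangement next to the axial C10 methyl.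

Step 13
Reactants: 22 methyl (1R,3S,4aS,5R,8aR)-3-hydroxy-1,4a-dimethyl-5-[2-(2-methyl-1,3-dioxolan-2-yl)ethyl]-6-oxodecahydronaphthalene-1-carboxylate
Product: 23 methyl (1R,3S,4aR,5S,8aR)-3-hydroxy-1,4a-dimethyl-6-methylidene-5-[2-(2-methyl-1,3-dioxolan-2-yl)ethyl]decahydronaphthalene-1-carboxylate
Conditions: Ph3PCH3Br, KOtBu (excess, preformed ylide), toluene, rt → 90 °C
Reagents that add atoms: methyltriphenylphosphonium bromide, C[P+](c1ccccc1)(c1ccccc1)c1ccccc1.[Br-]
Why: Wittig methylenation of the C8 ketone with excess non-stabilised ylide (one equivalent is consumed by the 2β-hydroxyl) installs the exocyclic C8=C17 alkene, a transformation well established for 9-substituted 8-oxo decalins; C9 stays in its stable equatorial configuration and the hindered C4 ester is not attacked.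

Step 14
Reactants: 23 methyl (1R,3S,4aR,5S,8aR)-3-hydroxy-1,4a-dimethyl-6-methylidene-5-[2-(2-methyl-1,3-dioxolan-2-yl)ethyl]decahydronaphthalene-1-carboxylate
Product: 24 methyl (1R,3S,4aR,5S,8aR)-3-hydroxy-1,4a-dimethyl-6-methylidene-5-(3-oxobutyl)decahydronaphthalene-1-carboxylate
Conditions: 1 M HCl, THF, rt
Reagents that add atoms: water, O
Why: Acid-catalysed hydrolysis of the dioxolane (acetal cleavage) in dilute aqueous acid at room temperature frees the C13 methyl ketone under conditions too mild to isomerise the exocyclic alkene; no stereocentre is involved.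

Step 15
Reactants: 24 methyl (1R,3S,4aR,5S,8aR)-3-hydroxy-1,4a-dimethyl-6-methylidene-5-(3-oxobutyl)decahydronaphthalene-1-carboxylate
Product: 25 methyl (1R,3S,4aR,5S,8aR)-3-hydroxy-5-[(3E)-5-methoxy-3-methyl-5-oxopent-3-en-1-yl]-1,4a-dimethyl-6-methylidenedecahydronaphthalene-1-carboxylate
Conditions: NaH, (MeO)2P(O)CH2CO2Me, THF, 0 °C → 60 °C
Reagents that add atoms: trimethyl phosphonoacetate, COC(=O)CP(=O)(OC)OC
Why: Horner–Wadsworth–Emmons olefination of the methyl ketone gives the trisubstituted enoate, the E isomer (ester trans to the C12 chain) being favoured by reversible addition and the less strained oxaphosphetane, with the minor Z isomer to be removed by chromatography; the 2β-alkoxide is a spectator.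

Step 16
Reactants: 25 methyl (1R,3S,4aR,5S,8aR)-3-hydroxy-5-[(3E)-5-methoxy-3-methyl-5-oxopent-3-en-1-yl]-1,4a-dimethyl-6-methylidenedecahydronaphthalene-1-carboxylate
Product: 27 (1R,3S,4aR,5S,8aR)-5-[(3E)-4-carboxy-3-methylbut-3-en-1-yl]-3-hydroxy-1,4a-dimethyl-6-methylidenedecahydronaphthalene-1-carboxylic acid, via dipotassium dicarboxylate 26 (not isolated)
Conditions: KOH, MeOH–H2O (3:1), reflux; then 1 M HCl, 0 °C, to pH 2
Reagents that add atoms: potassium hydroxide, [K+].[OH-]
Why: Saponification (acyl–oxygen cleavage by hydroxide) of the enoate and of the equatorial, neopentyl C4 ester, the latter needing prolonged heating, followed by acidification should give the diacid; the 2β-hydroxyl is trans to the C4 carboxyl and cannot lactonise, and no stereocentre is touched.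

Compound list
1 | (E)-4-methoxypent-3-en-2-one | CC(=O)/C=C(\C)OC | starting material
2 | potassium (3E)-4-methoxypenta-1,3-dien-2-olate | [K+].C=C([O-])/C=C(\C)OC | intermediate (not isolated)
3 | tert-butyl{[(3E)-4-methoxypenta-1,3-dien-2-yl]oxy}dimethylsilane | C=C(O[Si](C)(C)C(C)(C)C)/C=C(/OC)C | intermediate
4 | methyl tiglate, methyl (2E)-2-methylbut-2-enoate | C/C=C(\C)C(=O)OC | starting material
5 | methyl (2E)-2-methyl-4-oxobut-2-enoate | O=C/C=C(\C)C(=O)OC | intermediate
6 | methyl (1R,2S,3R)-5-[(tert-butyldimethylsilyl)oxy]-2-formyl-3-methoxy-1,3-dimethylcyclohex-4-ene-1-carboxylate (drawn as the endo adduct; the methoxy-bearing centre is lost) | O=C[C@@H]1[C@](C)(OC)C=C(O[Si](C)(C)C(C)(C)C)C[C@@]1(C)C(=O)OC | intermediate (not isolated)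
7 | methyl (1R,2R)-2-formyl-1,3-dimethyl-5-oxocyclohex-3-ene-1-carboxylate | O=C[C@@H]1C(C)=CC(=O)C[C@@]1(C)C(=O)OC | intermediate
8 | methyl (1R,2R)-2-ethenyl-1,3-dimethyl-5-oxocyclohex-3-ene-1-carboxylate | C=C[C@@H]1C(C)=CC(=O)C[C@@]1(C)C(=O)OC | intermediate
9 | methallyltrimethylsilane, trimethyl(2-methylprop-2-en-1-yl)silane | C=C(C)C[Si](C)(C)C | starting material
10 | methyl (1R,2R,3S)-2-ethenyl-1,3-dimethyl-3-(2-methylprop-2-en-1-yl)-5-oxocyclohexane-1-carboxylate | C=C[C@@H]1[C@@](C)(CC(C)=C)CC(=O)C[C@@]1(C)C(=O)OC | intermediate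
11 | bis-ozonide of 10 (both alkenes as 1,2,4-trioxolanes; ring centres as in 10) | O1OCOC1[C@@H]2[C@@](C)(CC3(C)OCOO3)CC(=O)C[C@@]2(C)C(=O)OC | intermediate (not isolated)
12 | methyl (1R,2R,3S)-2-formyl-1,3-dimethyl-5-oxo-3-(2-oxopropyl)cyclohexane-1-carboxylate | O=C[C@@H]1[C@@](C)(CC(C)=O)CC(=O)C[C@@]1(C)C(=O)OC | intermediate
13 | methyl (1R,4aR,8aR)-8-hydroxy-1,4a-dimethyl-3,6-dioxodecahydronaphthalene-1-carboxylate (either C8 epimer) | O=C1CC(O)[C@@H]2[C@](C)(CC(=O)C[C@@]2(C)C(=O)OC)C1 | intermediate (not isolated)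
14 | methyl (1R,4aR,8aR)-1,4a-dimethyl-3,6-dioxo-1,2,3,4,4a,5,6,8a-octahydronaphthalene-1-carboxylate | O=C1C=C[C@@H]2[C@](C)(CC(=O)C[C@@]2(C)C(=O)OC)C1 | intermediate
15 | methyl (1R,3S,4aR,8aR)-3,6-dihydroxy-1,4a-dimethyl-1,2,3,4,4a,5,6,8a-octahydronaphthalene-1-carboxylate (either C6 epimer of the naphthalene numbering) | OC1C=C[C@@H]2[C@](C)(C[C@H](O)C[C@@]2(C)C(=O)OC)C1 | intermediate
16 | methyl (1R,3S,4aR,8aR)-3-hydroxy-1,4a-dimethyl-6-oxo-1,2,3,4,4a,5,6,8a-octahydronaphthalene-1-carboxylate | O=C1C=C[C@@H]2[C@](C)(C[C@H](O)C[C@@]2(C)C(=O)OC)C1 | intermediate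
17 | 2-(2-bromoethyl)-2-methyl-1,3-dioxolane | CC1(CCBr)OCCO1 | starting material
18 | 2-(2-iodoethyl)-2-methyl-1,3-dioxolane | CC1(CCI)OCCO1 | intermediate
19 | dilithium salt of 16 (C2 alkoxide, C8–C9 dienolate) | [Li+].[Li+].[O-]C=1C=C[C@@H]2[C@](C)(C[C@H]([O-])C[C@@]2(C)C(=O)OC)C=1 | intermediate (not isolated)
20 | methyl (1R,3S,4aS,5S,8aR)-3-hydroxy-1,4a-dimethyl-5-[2-(2-methyl-1,3-dioxolan-2-yl)ethyl]-6-oxo-1,2,3,4,4a,5,6,8a-octahydronaphthalene-1-carboxylate (chain α at C9) | O=C1C=C[C@@H]2[C@](C)(C[C@H](O)C[C@@]2(C)C(=O)OC)[C@@H]1CCC3(C)OCCO3 | intermediate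
21 | methyl (1R,3S,4aS,5S,8aR)-3-hydroxy-1,4a-dimethyl-5-[2-(2-methyl-1,3-dioxolan-2-yl)ethyl]-6-oxodecahydronaphthalene-1-carboxylate (chain α at C9) | O=C1CC[C@@H]2[C@](C)(C[C@H](O)C[C@@]2(C)C(=O)OC)[C@@H]1CCC3(C)OCCO3 | intermediate (not isolated)
22 | methyl (1R,3S,4aS,5R,8aR)-3-hydroxy-1,4a-dimethyl-5-[2-(2-methyl-1,3-dioxolan-2-yl)ethyl]-6-oxodecahydronaphthalene-1-carboxylate (chain β at C9) | O=C1CC[C@@H]2[C@](C)(C[C@H](O)C[C@@]2(C)C(=O)OC)[C@H]1CCC3(C)OCCO3 | intermediate
23 | methyl (1R,3S,4aR,5S,8aR)-3-hydroxy-1,4a-dimethyl-6-methylidene-5-[2-(2-methyl-1,3-dioxolan-2-yl)ethyl]decahydronaphthalene-1-carboxylate | C=C1CC[C@@H]2[C@](C)(C[C@H](O)C[C@@]2(C)C(=O)OC)[C@H]1CCC3(C)OCCO3 | intermediate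
24 | methyl (1R,3S,4aR,5S,8aR)-3-hydroxy-1,4a-dimethyl-6-methylidene-5-(3-oxobutyl)decahydronaphthalene-1-carboxylate | C=C1CC[C@@H]2[C@](C)(C[C@H](O)C[C@@]2(C)C(=O)OC)[C@H]1CCC(C)=O | intermediate
25 | methyl (1R,3S,4aR,5S,8aR)-3-hydroxy-5-[(3E)-5-methoxy-3-methyl-5-oxopent-3-en-1-yl]-1,4a-dimethyl-6-methylidenedecahydronaphthalene-1-carboxylate | C=C1CC[C@@H]2[C@](C)(C[C@H](O)C[C@@]2(C)C(=O)OC)[C@H]1CC/C(C)=C/C(=O)OC | intermediate
26 | dipotassium salt of 27 | [K+].[K+].C=C1CC[C@@H]2[C@](C)(C[C@H](O)C[C@@]2(C)C(=O)[O-])[C@H]1CC/C(C)=C/C(=O)[O-] | intermediate (not isolated)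
27 | (1R,3S,4aR,5S,8aR)-5-[(3E)-4-carboxy-3-methylbut-3-en-1-yl]-3-hydroxy-1,4a-dimethyl-6-methylidenedecahydronaphthalene-1-carboxylic acid (2β-hydroxylabda-8(17),13E-diene-15,18-dioic acid) | C=C1CC[C@@H]2[C@](C)(C[C@H](O)C[C@@]2(C)C(=O)O)[C@H]1CC/C(C)=C/C(=O)O | target

Total step count: 16. Longest linear sequence: 14 steps (step 1 or 2, then steps 3–9 and 11–16).

Steps most likely to fail

Step 3. The formyl group of 7 sits on the γ-carbon of the enone, so enolisation toward the fully conjugated dienol during the acid unmasking, or during any delay, would erode the C5 configuration. A slow cycloaddition of a diene whose methyl group points inward would make this worse by lengthening exposure to the acidic catalyst. In the fallback the aldehyde is removed before the enone exists. The cycloaddition is run as in step 3 but quenched with Et3N instead of acid, and crude cycloadduct 6 is treated with salt-free Ph3P=CH2 in THF at −78 °C → 0 °C. This Wittig methylenation gives methyl (1R,2S,3S)-5-[(tert-butyldimethylsilyl)oxy]-2-ethenyl-3-methoxy-1,3-dimethylcyclohex-4-ene-1-carboxylate F1. CF3CO2H in CH2Cl2 at 0 °C then cleaves the silyl enol ether and eliminates methanol, and the route is rejoined at 8.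

Step 5. Bond formation at C10, flanked by C5 and the quaternary C4, may be so slow that protodesilylation of the allylsilane and Lewis-acid-induced isomerisation of the skipped diene outrun the addition. The fallback replaces Lewis-acid activation by organocopper conjugate transfer. Compound 8 is treated with methallylmagnesium chloride, CuBr·SMe2, LiCl and Me3SiCl in THF at −78 °C. The allylic copper species should add 1,4 anti to the vinyl group, and the enolate is trapped as the C1=C2 trimethylsilyl enol ether of 10, methyl (1R,2R,3R)-2-ethenyl-1,3-dimethyl-3-(2-methylprop-2-en-1-yl)-5-[(trimethylsilyl)oxy]cyclohex-4-ene-1-carboxylate F2. Dilute HCl in THF at 0 °C hydrolyses F2 to 10, where the route is rejoined.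

Step 11. Substitution at the enolate carbon next to the quaternary C10 may be slow, so that dehydroiodination of 18 and proton exchange between enolate and product compete. The fallback uses an aldol addition, which is fast even at hindered enolates, and lets the hydrogenation of step 12 remove the extra unsaturation.
- Ethyl (2-methyl-1,3-dioxolan-2-yl)acetate is reduced with iBu2AlH in CH2Cl2 at −78 °C to (2-methyl-1,3-dioxolan-2-yl)acetaldehyde F3.
- Compound 16 is deprotonated as in step 11 and the enolate is treated with F3 at −78 °C, giving the aldol methyl (1R,3S,4aS,8aR)-3-hydroxy-5-[1-hydroxy-2-(2-methyl-1,3-dioxolan-2-yl)ethyl]-1,4a-dimethyl-6-oxo-1,2,3,4,4a,5,6,8a-octahydronaphthalene-1-carboxylate F4.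
- MsCl and Et3N in CH2Cl2 at 0 °C convert the unhindered side-chain hydroxyl into the corresponding methanesulfonate F5, the shielded 2β-hydroxyl being left.
- DBU in CH2Cl2 at rt eliminates it to the cross-conjugated dienone methyl (1R,3S,4aS,8aR)-3-hydroxy-1,4a-dimethyl-5-[2-(2-methyl-1,3-dioxolan-2-yl)ethylidene]-6-oxo-1,2,3,4,4a,5,6,8a-octahydronaphthalene-1-carboxylate F6.
- Hydrogenation of F6 under the conditions of step 12 saturates both C=C bonds, and the same methoxide equilibration delivers 22, where the route is rejoined.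

Further compounds
F1 | step 3 | methyl (1R,2S,3S)-5-[(tert-butyldimethylsilyl)oxy]-2-ethenyl-3-methoxy-1,3-dimethylcyclohex-4-ene-1-carboxylate | C=C[C@@H]1[C@](C)(OC)C=C(O[Si](C)(C)C(C)(C)C)C[C@@]1(C)C(=O)OC
F2 | step 5 | methyl (1R,2R,3R)-2-ethenyl-1,3-dimethyl-3-(2-methylprop-2-en-1-yl)-5-[(trimethylsilyl)oxy]cyclohex-4-ene-1-carboxylate | C=C[C@@H]1[C@@](C)(CC(C)=C)C=C(O[Si](C)(C)C)C[C@@]1(C)C(=O)OC
F3 | step 11 | (2-methyl-1,3-dioxolan-2-yl)acetaldehyde | CC1(CC=O)OCCO1
F4 | step 11 | methyl (1R,3S,4aS,8aR)-3-hydroxy-5-[1-hydroxy-2-(2-methyl-1,3-dioxolan-2-yl)ethyl]-1,4a-dimethyl-6-oxo-1,2,3,4,4a,5,6,8a-octahydronaphthalene-1-carboxylate (epimers at C5 and at the carbinol carbon) | O=C1C=C[C@@H]2[C@](C)(C[C@H](O)C[C@@]2(C)C(=O)OC)C1C(O)CC3(C)OCCO3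
F5 | step 11 | side-chain methanesulfonate of F4 | O=C1C=C[C@@H]2[C@](C)(C[C@H](O)C[C@@]2(C)C(=O)OC)C1C(OS(C)(=O)=O)CC3(C)OCCO3
F6 | step 11 | methyl (1R,3S,4aS,8aR)-3-hydroxy-1,4a-dimethyl-5-[2-(2-methyl-1,3-dioxolan-2-yl)ethylidene]-6-oxo-1,2,3,4,4a,5,6,8a-octahydronaphthalene-1-carboxylate (either alkene geometry) | O=C1C=C[C@@H]2[C@](C)(C[C@H](O)C[C@@]2(C)C(=O)OC)C1=CCC3(C)OCCO3
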